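**Retrosynthesis**
- Tsangin C is the anti (3S,4R) aldol-type ester ArCH(OAroyl)–CH(Me)–C(=O)Me, with Ar = 3,4,5-trimethoxyphenyl. No rings need to be built; both aryl rings come from commercial materials.
- Disconnect the aroyl ester (Ar'CO–O). This leaves a β-hydroxy methyl ketone.
- Convert the methyl ketone into a terminal vinyl group by a Wacker oxidation. This gives an anti homoallylic alcohol, which is the product of an (E)-crotylboration of 3,4,5-trimethoxybenzaldehyde.
- Both stereocenters are set in one step, by Brown asymmetric (E)-crotylation. The esterification and Wacker steps then proceed without touching them.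

**Assumption:** the target SMILES corresponds to (3S,4R) (anti) in butan-2-one numbering. The Ipc₂B reagent enantiomer that gives Re-face attack on the aldehyde, and hence (1R,2R) alcohol **4**, is taken to be the (+)-Ipc₂BOMe series from (−)-α-pinene. This should be confirmed by optical rotation or Mosher analysis.

**Step 1**
Reactants: **1** 3,4,5-trimethoxybenzaldehyde; **2** trans-2-butene; **3** (+)-B-methoxydiisopinocampheylborane, (+)-Ipc₂BOMe
Product: **4** (1R,2R)-2-methyl-1-(3,4,5-trimethoxyphenyl)but-3-en-1-ol (anti)
Conditions: (i) **2**, KOtBu, n-BuLi, THF, –45 °C; (ii) **3**, –78 °C; (iii) BF₃·OEt₂; (iv) **1**, –78 °C; (v) NaOH, H₂O₂, 0 °C to rt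
Reagents that add atoms: trans-2-butene, C/C=C/C (becomes the crotyl unit)
Why: Brown asymmetric crotylboration. The (E)-crotylpotassium gives the (E)-crotyl-Ipc₂B reagent, which reacts through a Zimmerman–Traxler chair transition state. This gives the anti relative configuration, and the chiral Ipc ligands direct attack to the Re face of the aldehyde, setting (1R,2R). The oxidative workup only cleaves the B–O bond.

**Step 2**
Reactants: **4**; **5** 3,4,5-trimethoxybenzoyl chloride
Product: **6** (1R,2R)-2-methyl-1-(3,4,5-trimethoxyphenyl)but-3-en-1-yl 3,4,5-trimethoxybenzoate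
Conditions: **5**, Et₃N, DMAP (cat.), CH₂Cl₂, 0 °C to rt
Reagents that add atoms: 3,4,5-trimethoxybenzoyl chloride, COc1cc(C(=O)Cl)cc(OC)c1OC
Why: DMAP-catalysed O-acylation of a secondary alcohol proceeds with retention, since the C–O bond is not broken. Acylating before the Wacker step avoids handling a β-hydroxy ketone, which is prone to retro-aldol reaction and epimerisation.

**Step 3**
Reactants: **6**
Product: **7** Tsangin C, (3S,4R)-4-(3,4,5-trimethoxybenzoyloxy)-3-methyl-4-(3,4,5-trimethoxyphenyl)butan-2-one
Conditions: PdCl₂ (10 mol%), CuCl (1 equiv), O₂ (balloon), DMF/H₂O 7:1, rt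
Reagents that add atoms: water, O (the ketone oxygen comes from water; O₂ is only the terminal oxidant)
Why: Tsuji–Wacker oxidation converts the terminal monosubstituted alkene to the methyl ketone with Markovnikov selectivity. No new stereocenter forms. The aryl ester and the electron-rich arenes are inert, and the mild, near-neutral conditions leave the α-methyl stereocenter intact. This converts the CH=CH₂ group into C(=O)CH₃ and leaves both stereocenters unchanged. CIP descriptors at the methine carbon change from R to S only because the substituent priorities change.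

**Checks**
- Formulas: **4** C₁₄H₂₀O₄; **6** C₂₄H₃₀O₈; **7** C₂₄H₃₀O₉. This matches the target: two trimethoxyaryl units, ester, ketone, one methyl.
- Stereochemistry: CIP analysis of the target SMILES gives the carbinol carbon R and the α-methyl carbon S. This is the anti isomer. Alkene **4** is (1R,2R), the known anti descriptor set for 2-methyl-1-arylbut-3-en-1-ols.
- Protecting groups: none are needed.

**Compound list**

| No. | Name | SMILES | Role |
|---|---|---|---|
| 1 | 3,4,5-trimethoxybenzaldehyde | COc1cc(C=O)cc(OC)c1OC | starting material |
| 2 | trans-2-butene | C/C=C/C | starting material |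
| 3 | (+)-B-methoxydiisopinocampheylborane (two (1S,2R,3S,5S)-isopinocampheyl groups, from (−)-α-pinene) | COB([C@H]1C[C@H]2C[C@H](C2(C)C)[C@@H]1C)[C@H]1C[C@H]2C[C@H](C2(C)C)[C@@H]1C | starting material (chiral reagent) |
| 4 | (1R,2R)-2-methyl-1-(3,4,5-trimethoxyphenyl)but-3-en-1-ol | O[C@@H](c1cc(OC)c(OC)c(OC)c1)[C@H](C)C=C | intermediate |
| 5 | 3,4,5-trimethoxybenzoyl chloride | COc1cc(C(=O)Cl)cc(OC)c1OC | starting material |
| 6 | (1R,2R)-2-methyl-1-(3,4,5-trimethoxyphenyl)but-3-en-1-yl 3,4,5-trimethoxybenzoate | COc1cc(C(=O)O[C@@H](c2cc(OC)c(OC)c(OC)c2)[C@H](C)C=C)cc(OC)c1OC | intermediate |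
| 7 | Tsangin C | COc1cc(C(=O)O[C@@H](c2cc(OC)c(OC)c(OC)c2)[C@H](C)C(C)=O)cc(OC)c1OC | target |

**Totals:** 3 steps; longest linear sequence 3 steps.

**Three steps most likely to fail**
1. **Step 1 (crotylboration).** Enantiofacial sense and ee with an electron-rich aldehyde, and the correct Ipc enantiomer series.
2. **Step 3 (Wacker).** Possible β-elimination of the aroate to the enone, α-epimerisation, or aldehyde regioisomer formation. Fallback: an Evans/Crimmins-type anti-aldol of an N-propionyl oxazolidinone (or thiazolidinethione) with **1**, then conversion to the Weinreb amide, MeMgBr addition and final aroylation with **5**.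
3. **Step 2 (esterification).** The hindered benzylic alcohol may acylate slowly, or a competing elimination may occur. Fallback: reorder the sequence. Do a hydroxyl-directed Wacker oxidation of free alcohol **4** to the β-hydroxy ketone, then aroylate it with 3,4,5-trimethoxybenzoic acid by Yamaguchi or Steglich esterification under mild, low-temperature conditions to avoid retro-aldol.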